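**Strategy.** The pyrrole ring is disconnected at C3–C4 and N1–C5. This reveals two identical (5-bromo-1-tosylindol-3-yl)acetaldehyde halves joined N–N as a symmetric azine: each CHO carbon becomes C2 or C5, and each indolylic CH2 carbon becomes C3 or C4 with its indole ring attached. An acylative Piloty–Robinson reaction of that azine forges C3–C4 by a [3,3] shift and closes N1–C5 in one operation. It exploits the twofold symmetry of the 3,4-bis(indol-3-yl)pyrrole core. The C2 ester, the only feature that breaks this symmetry, is then placed on either of the two equivalent α-carbons, and the tosyl groups are removed last.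

Key step: step 5

Assumption (remark on the chemistry): under the acylative conditions chosen, the ring nitrogen first emerges benzoylated and the second nitrogen leaves as benzamide, not as ammonia. The N-benzoyl group is methanolysed in the same operation, so the isolated key-step product is the N–H pyrrole. The C=N geometry of the azine (drawn E,E) and the enamide geometry of 13 have no bearing on the outcome.

Step 1
Reactants: 1 5-bromoindole-3-acetic acid; 2 1,1'-carbonyldiimidazole; 3 N,O-dimethylhydroxylamine hydrochloride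
Product: 5 2-(5-bromo-1H-indol-3-yl)-N-methoxy-N-methylacetamide, via acyl imidazolide 4 (not isolated)
Conditions: CDI (1.1 equiv), THF, rt; then MeNHOMe·HCl (1.2 equiv), rt
Reagents that add atoms: N,O-dimethylhydroxylamine hydrochloride, CNOC.Cl
Why: Carbonyldiimidazole activation of the acid to acyl imidazolide 4 and its aminolysis is a standard Weinreb amide coupling, and the weakly nucleophilic indole N–H should not compete.

Step 2
Reactants: 5 2-(5-bromo-1H-indol-3-yl)-N-methoxy-N-methylacetamide; 6 p-toluenesulfonyl chloride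
Product: 7 2-(5-bromo-1-tosyl-1H-indol-3-yl)-N-methoxy-N-methylacetamide
Conditions: TsCl (1.2 equiv), powdered NaOH, n-Bu4NHSO4 (cat.), CH2Cl2, 0 °C to rt
Reagents that add atoms: p-toluenesulfonyl chloride, Cc1ccc(S(Cl)(=O)=O)cc1
Why: Phase-transfer N-sulfonylation of the indole, in which the indolide formed by NaOH attacks TsCl; the tertiary amide has no N–H and should resist these conditions, and the sulfonyl group later stabilises the aldehyde and deactivates the indole rings.

Step 3
Reactants: 7 2-(5-bromo-1-tosyl-1H-indol-3-yl)-N-methoxy-N-methylacetamide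
Product: 8 (5-bromo-1-tosyl-1H-indol-3-yl)acetaldehyde
Conditions: i-Bu2AlH (1.5 equiv), THF, −78 °C; aq. KNaC4H4O6 (potassium sodium tartrate)
Reagents that add atoms: none
Why: Weinreb amide reduction, in which hydride addition gives a chelated tetrahedral aluminium intermediate that holds until the quench, so over-reduction should be avoided while sulfonamide and aryl bromide stay inert at −78 °C; the enolisable aldehyde is taken on crude.

Step 4
Reactants: 8 (5-bromo-1-tosyl-1H-indol-3-yl)acetaldehyde (2 equiv); 9 hydrazine hydrate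
Product: 11 (1E,2E)-1,2-bis[2-(5-bromo-1-tosyl-1H-indol-3-yl)ethylidene]hydrazine, via mono-hydrazone 10 (not isolated)
Conditions: N2H4·H2O (0.5 equiv), MgSO4, EtOH/CH2Cl2, 0 °C to rt
Reagents that add atoms: hydrazine hydrate, NN.O
Why: Azine formation by double condensation of hydrazine with an unhindered aldehyde through mono-hydrazone 10, driven by dehydration; half an equivalent of hydrazine should favour the symmetric azine over the hydrazone.

Step 5
Reactants: 11 (1E,2E)-1,2-bis[2-(5-bromo-1-tosyl-1H-indol-3-yl)ethylidene]hydrazine; 12 benzoyl chloride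
Product: 15 3,4-bis(5-bromo-1-tosyl-1H-indol-3-yl)-1H-pyrrole, via dibenzoyl bis-ene-hydrazine 13 (not isolated), via N-benzoylpyrrole 14 (not isolated)
Conditions: PhCOCl (2.2 equiv), pyridine, 170 °C (sealed tube, microwave); aqueous work-up; then NaOMe (0.2 equiv), MeOH/THF, 0 °C
Reagents that add atoms: none
Why: Benzoyl chloride acylates both azine nitrogens and pyridine removes a proton from each indolylic CH2, giving the styrene-like N,N'-dibenzoyl bis-ene-hydrazine 13, whose 3,4-diaza-Cope ([3,3]-sigmatropic) shift forms the future C3–C4 bond as the weak N–N bond breaks. The transient 1,4-bis(N-acylimine) tautomerises to an enamide whose N–H adds to the other acylimine carbon in a 5-exo-trig closure (N1–C5), and β-elimination of benzamide aromatises the ring to N-benzoylpyrrole 14. This is the acylative Piloty–Robinson pyrrole synthesis, established for azines of enolisable aldehydes and mechanistically akin to the Fischer indole rearrangement. No stereocentre remains, because the two sp3 carbons created in the shift become sp2 on aromatisation. The step needs only homo-coupling and one direction of enamide formation: the azine is symmetric, each C=N has a single α-CH2, aryl conjugation lowers the barrier of the shift, and the N-tosyl groups keep the indole nitrogens and C2 positions out of the acylation. Catalytic methoxide at 0 °C then transfers the activated N-benzoyl group of 14 to methanol much faster than it attacks an indole sulfonamide and should release N–H pyrrole 15.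

Step 6
Reactants: 15 3,4-bis(5-bromo-1-tosyl-1H-indol-3-yl)-1H-pyrrole; 16 trichloroacetyl chloride
Product: 17 1-[3,4-bis(5-bromo-1-tosyl-1H-indol-3-yl)-1H-pyrrol-2-yl]-2,2,2-trichloroethan-1-one
Conditions: Cl3CCOCl (1.5 equiv), CH2Cl2, 0 °C to rt
Reagents that add atoms: trichloroacetyl chloride, O=C(Cl)C(Cl)(Cl)Cl
Why: Uncatalysed Friedel–Crafts-type trichloroacetylation of an N–H pyrrole at an α-carbon; C2 and C5 are equivalent by symmetry, the first acyl group deactivates the ring against a second, and the N-sulfonylindoles are too electron-poor to react.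

Step 7
Reactants: 17 1-[3,4-bis(5-bromo-1-tosyl-1H-indol-3-yl)-1H-pyrrol-2-yl]-2,2,2-trichloroethan-1-one; 18 sodium methoxide
Product: 20 methyl 3,4-bis(5-bromo-1H-indol-3-yl)-1H-pyrrole-2-carboxylate, via bis-tosyl methyl ester 19 (not isolated)
Conditions: NaOMe (6 equiv), MeOH/THF, 0 °C to rt; then 60 °C; aq. NH4Cl
Reagents that add atoms: sodium methoxide, C[O-].[Na+]
Why: Haloform-type cleavage of the trichloromethyl ketone by methoxide should give methyl ester 19 at room temperature, and on warming methoxide attacks the sulfonyl sulfur of each N-tosylindole (nucleophilic desulfonylation with indolide as leaving group); ester exchange is degenerate in methanol and the aryl bromides are untouched.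

**Compound list**

1 | 5-bromoindole-3-acetic acid | OC(=O)Cc1c[nH]c2ccc(Br)cc12 | starting material
2 | 1,1'-carbonyldiimidazole | O=C(n1ccnc1)n1ccnc1 | starting material
3 | N,O-dimethylhydroxylamine hydrochloride | CNOC.Cl | starting material
4 | 2-(5-bromo-1H-indol-3-yl)-1-(imidazol-1-yl)ethan-1-one (acyl imidazolide) | O=C(Cc1c[nH]c2ccc(Br)cc12)n1ccnc1 | intermediate (not isolated)
5 | 2-(5-bromo-1H-indol-3-yl)-N-methoxy-N-methylacetamide | CON(C)C(=O)Cc1c[nH]c2ccc(Br)cc12 | intermediate
6 | p-toluenesulfonyl chloride | Cc1ccc(S(Cl)(=O)=O)cc1 | starting material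
7 | 2-(5-bromo-1-tosyl-1H-indol-3-yl)-N-methoxy-N-methylacetamide | CON(C)C(=O)Cc1cn(S(=O)(=O)c2ccc(C)cc2)c2ccc(Br)cc12 | intermediate
8 | (5-bromo-1-tosyl-1H-indol-3-yl)acetaldehyde | O=CCc1cn(S(=O)(=O)c2ccc(C)cc2)c2ccc(Br)cc12 | intermediate
9 | hydrazine hydrate | NN.O | starting material
10 | (E)-[2-(5-bromo-1-tosyl-1H-indol-3-yl)ethylidene]hydrazine (mono-hydrazone) | N/N=C/Cc1cn(S(=O)(=O)c2ccc(C)cc2)c2ccc(Br)cc12 | intermediate (not isolated)
11 | (1E,2E)-1,2-bis[2-(5-bromo-1-tosyl-1H-indol-3-yl)ethylidene]hydrazine (azine) | O=S(=O)(c1ccc(C)cc1)n1cc(C/C=N/N=C/Cc2cn(S(=O)(=O)c3ccc(C)cc3)c3ccc(Br)cc23)c2cc(Br)ccc21 | intermediate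
12 | benzoyl chloride | O=C(Cl)c1ccccc1 | starting material
13 | N,N'-dibenzoyl-N,N'-bis[(E)-2-(5-bromo-1-tosyl-1H-indol-3-yl)ethenyl]hydrazine | O=C(c1ccccc1)N(/C=C/c1cn(S(=O)(=O)c2ccc(C)cc2)c2ccc(Br)cc12)N(/C=C/c1cn(S(=O)(=O)c2ccc(C)cc2)c2ccc(Br)cc12)C(=O)c1ccccc1 | intermediate (not isolated)
14 | [3,4-bis(5-bromo-1-tosyl-1H-indol-3-yl)-1H-pyrrol-1-yl](phenyl)methanone | O=C(c1ccccc1)n1cc(-c2cn(S(=O)(=O)c3ccc(C)cc3)c3ccc(Br)cc23)c(-c2cn(S(=O)(=O)c3ccc(C)cc3)c3ccc(Br)cc23)c1 | intermediate (not isolated)
15 | 3,4-bis(5-bromo-1-tosyl-1H-indol-3-yl)-1H-pyrrole | c1[nH]cc(-c2cn(S(=O)(=O)c3ccc(C)cc3)c3ccc(Br)cc23)c1-c1cn(S(=O)(=O)c2ccc(C)cc2)c2ccc(Br)cc12 | intermediate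
16 | trichloroacetyl chloride | O=C(Cl)C(Cl)(Cl)Cl | starting material
17 | 1-[3,4-bis(5-bromo-1-tosyl-1H-indol-3-yl)-1H-pyrrol-2-yl]-2,2,2-trichloroethan-1-one | O=C(c1[nH]cc(-c2cn(S(=O)(=O)c3ccc(C)cc3)c3ccc(Br)cc23)c1-c1cn(S(=O)(=O)c2ccc(C)cc2)c2ccc(Br)cc12)C(Cl)(Cl)Cl | intermediate
18 | sodium methoxide | C[O-].[Na+] | starting material
19 | methyl 3,4-bis(5-bromo-1-tosyl-1H-indol-3-yl)-1H-pyrrole-2-carboxylate | COC(=O)c1[nH]cc(-c2cn(S(=O)(=O)c3ccc(C)cc3)c3ccc(Br)cc23)c1-c1cn(S(=O)(=O)c2ccc(C)cc2)c2ccc(Br)cc12 | intermediate (not isolated)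
20 | methyl 3,4-bis(5-bromo-1H-indol-3-yl)-1H-pyrrole-2-carboxylate | COC(=O)c1[nH]cc(-c2c[nH]c3ccc(Br)cc23)c1-c1c[nH]c2ccc(Br)cc12 | target

**Step count.** Total: 7 steps. Longest linear sequence: 7 steps (1 to 20).

**Steps most likely to fail**

1. Step 5 (key step). The double N-acylation and enamide formation may stay incomplete, or the ene-hydrazine may oligomerise thermally before the sigmatropic shift. The fallback builds the C3–C4 bond by oxidative enolate dimerisation and closes the ring by Paal–Knorr condensation. It sets out from 7: deprotonation with LiN(SiMe3)2 in THF at −78 °C and addition of I2 (0.5 equiv) should couple two enolates to 2,3-bis(5-bromo-1-tosyl-1H-indol-3-yl)-N1,N4-dimethoxy-N1,N4-dimethylbutanediamide F1, a mixture of meso and racemic diastereomers that converge later. Reduction of both Weinreb amides with i-Bu2AlH in THF at −78 °C should give 2,3-bis(5-bromo-1-tosyl-1H-indol-3-yl)butanedial F2. This is condensed crude with NH4OAc in AcOH at 60 °C and comes back to the route at 15.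

2. Step 7. The sulfonate ester formed transiently during S–N cleavage may methylate a pyrrole or indole nitrogen, or cleavage of the second sulfonamide may stall. The fallback replaces methoxide by hydroxide, so no alkylating agent is formed, and esterifies afterwards. It sets out from 17: aqueous NaOH in dioxane at 70 °C should cleave the trichloromethyl ketone and both sulfonamides, and careful acidification at 0 °C should give 3,4-bis(5-bromo-1H-indol-3-yl)-1H-pyrrole-2-carboxylic acid F3. Treatment with Me3SiCHN2 in MeOH/toluene at 0 °C methylates only the carboxylic acid and comes back to the route at 20.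

3. Step 3. The arylacetaldehyde may enolise and self-condense, or oxidise in air, during the aqueous aluminium work-up and any purification. The fallback takes the reduction through to a stable alcohol and regenerates the aldehyde under neutral, non-aqueous conditions just before use. It sets out from 7: i-Bu2AlH in THF at −78 °C followed by NaBH4 and MeOH at 0 °C in the same flask should give 2-(5-bromo-1-tosyl-1H-indol-3-yl)ethan-1-ol F4, which can be purified and stored. Oxidation with Dess–Martin periodinane and NaHCO3 in CH2Cl2 at rt, followed by filtration, comes back to the route at 8, which is condensed at once in step 4.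

**Further compounds**

F1 | step 5 | 2,3-bis(5-bromo-1-tosyl-1H-indol-3-yl)-N1,N4-dimethoxy-N1,N4-dimethylbutanediamide (meso and racemic diastereomers, mixture) | CON(C)C(=O)C(c1cn(S(=O)(=O)c2ccc(C)cc2)c2ccc(Br)cc12)C(C(=O)N(C)OC)c1cn(S(=O)(=O)c2ccc(C)cc2)c2ccc(Br)cc12
F2 | step 5 | 2,3-bis(5-bromo-1-tosyl-1H-indol-3-yl)butanedial (diastereomer mixture) | O=CC(c1cn(S(=O)(=O)c2ccc(C)cc2)c2ccc(Br)cc12)C(C=O)c1cn(S(=O)(=O)c2ccc(C)cc2)c2ccc(Br)cc12
F3 | step 7 | 3,4-bis(5-bromo-1H-indol-3-yl)-1H-pyrrole-2-carboxylic acid | OC(=O)c1[nH]cc(-c2c[nH]c3ccc(Br)cc23)c1-c1c[nH]c2ccc(Br)cc12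
F4 | step 3 | 2-(5-bromo-1-tosyl-1H-indol-3-yl)ethan-1-ol | OCCc1cn(S(=O)(=O)c2ccc(C)cc2)c2ccc(Br)cc12
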